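**Retrosynthetic overview**

- The strategy rests on the pyranone ring: O1 (on C8a) and C4 (on C4a) sit on neighbouring benzene carbons, with the C5 oxygen directly beside C4a. A 3-(methoxymethoxy)-5-alkoxybenzyne that takes up the O and the CH of DMF across its triple bond delivers exactly this pattern; dimethyl malonate then supplies C3 and C2 (C4–C3, O1–C2). The 5- and 7-oxygens are thereby told apart by the ring construction.
- The aryne precursor is an ortho-silylaryl triflate made from 2-bromoresorcinol (retro-Brook/triflation, MOM ether, C–H borylation/oxidation para to silicon) and joined to the side-chain alcohol by Mitsunobu etherification.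
- The side chain is cut at C7′–C8′: an (E)-alkenyl iodide from geraniol (C1′–C7′) and a primary triflate from D-tartrate acetonide (C8′–C11′, carrying both stereocentres).
- Only one ring is formed, the pyranone, in step 16. Saponification, protodecarboxylation and one acid deprotection then give the target.

Key step: step 16

Remark: side-chain carbons are called C1′ (OCH2) to C11′ (CMe2O). SC stands for the protected side chain (2E,6E)-8-[(4R,5S)-2,2-dimethyl-5-{2-[(triethylsilyl)oxy]propan-2-yl}-1,3-dioxolan-4-yl]-3,7-dimethylocta-2,6-dien-1-yl. 2-Bromoresorcinol, geraniol and dimethyl 2,3-O-isopropylidene-D-tartrate are taken as commercial.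

**Arene fragment**

Step 1
Reactants: 1 2-bromoresorcinol
Product: 2 2-bromo-1,3-bis(trimethylsilyloxy)benzene
Conditions: HMDS (1.5 equiv), THF, 70 °C; evaporate
Reagents that add atoms: hexamethyldisilazane, C[Si](C)(C)N[Si](C)(C)C
Why: O-silylation of both phenols by silyl transfer from HMDS (loss of NH3) prepares the ortho-bromoaryl silyl ether needed for the retro-Brook sequence.

Step 2
Reactants: 2 2-bromo-1,3-bis(trimethylsilyloxy)benzene
Product: 6 3-hydroxy-2-(trimethylsilyl)phenyl trifluoromethanesulfonate, via aryllithium 3 (not isolated), via lithium phenoxide 4 (not isolated), via silyl ether triflate 5 (not isolated)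
Conditions: n-BuLi (1.05 equiv), THF, −78 °C; Tf2O (1.1 equiv), −78 °C; then MeOH, AcOH (cat.), 23 °C
Reagents that add atoms: trifluoromethanesulfonic anhydride, O=S(=O)(OS(=O)(=O)C(F)(F)F)C(F)(F)F
Why: Bromine–lithium exchange followed by anionic 1,3 O→C silyl migration (retro-Brook rearrangement) should give phenoxide 4, which is O-triflated, and mild methanolysis of the remaining aryl silyl ether frees one phenol, so the two oxygens of the symmetric diol are differentiated by the migration itself.

Step 3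
Reactants: 6 3-hydroxy-2-(trimethylsilyl)phenyl trifluoromethanesulfonate
Product: 7 3-(methoxymethoxy)-2-(trimethylsilyl)phenyl trifluoromethanesulfonate
Conditions: MOMCl (1.3 equiv), i-Pr2NEt (1.5 equiv), CH2Cl2, 0 °C
Reagents that add atoms: chloromethyl methyl ether, COCCl
Why: O-alkylation of the phenol (Williamson-type) with a weak amine base at 0 °C keeps the phenoxide concentration low, so the silyl triflate should not be activated.

Step 4
Reactants: 7 3-(methoxymethoxy)-2-(trimethylsilyl)phenyl trifluoromethanesulfonate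
Product: 9 5-hydroxy-3-(methoxymethoxy)-2-(trimethylsilyl)phenyl trifluoromethanesulfonate, via arylboronate 8 (not isolated)
Conditions: [Ir(OMe)(cod)]2 (1.5 mol %), dtbpy (3 mol %), B2pin2 (1.0 equiv), THF, 70 °C; then KHSO5 (Oxone), acetone/H2O, 23 °C
Reagents that add atoms: potassium peroxymonosulfate KHSO5 (the phenol oxygen), [K+].[O-]S(=O)(=O)OO; bis(pinacolato)diboron (boron of intermediate 8 only), CC1(C)OB(OC1(C)C)B1OC(C)(C)C(C)(C)O1
Why: Sterically controlled iridium-catalysed C–H borylation (Ishiyama–Miyaura–Hartwig) should occur at the only C–H without an ortho substituent (para to silicon), and ipso-oxidation of the boronate in the same pot gives the phenol while triflate, aryl silane and MOM ether are spectators.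

**Triol fragment (C8′–C11′)**

Step 5
Reactants: 10 dimethyl 2,3-O-isopropylidene-D-tartrate
Product: 11 methyl (4S,5R)-5-(hydroxymethyl)-2,2-dimethyl-1,3-dioxolane-4-carboxylate
Conditions: NaBH4 (0.6 equiv), MeOH, −10 → 0 °C
Reagents that add atoms: none
Why: Partial borohydride reduction of the activated α-alkoxy diester (desymmetrisation of the C2-symmetric diester) should stop mainly at the hydroxy ester with limiting hydride at low temperature; both stereocentres come unchanged from the chiral pool and the trans-dioxolane is the stable arrangement.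

Step 6
Reactants: 11 methyl (4S,5R)-5-(hydroxymethyl)-2,2-dimethyl-1,3-dioxolane-4-carboxylate
Product: 12 2-[(4S,5R)-5-(hydroxymethyl)-2,2-dimethyl-1,3-dioxolan-4-yl]propan-2-ol
Conditions: MeMgBr (4 equiv), THF, 0 → 23 °C; aq. NH4Cl
Reagents that add atoms: methylmagnesium bromide, C[Mg]Br
Why: Double Grignard addition to the ester builds the tertiary carbinol C11′ without touching the stereocentres.

Step 7
Reactants: 12 2-[(4S,5R)-5-(hydroxymethyl)-2,2-dimethyl-1,3-dioxolan-4-yl]propan-2-ol
Product: 14 [(4R,5S)-2,2-dimethyl-5-{2-[(triethylsilyl)oxy]propan-2-yl}-1,3-dioxolan-4-yl]methyl trifluoromethanesulfonate, via hydroxy triflate 13 (not isolated)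
Conditions: Tf2O (1.05 equiv), 2,6-lutidine (3 equiv), CH2Cl2, −78 °C; then TESOTf (1.2 equiv), −78 → −40 °C; used at once
Reagents that add atoms: trifluoromethanesulfonic anhydride, O=S(=O)(OS(=O)(=O)C(F)(F)F)C(F)(F)F; triethylsilyl trifluoromethanesulfonate, CC[Si](CC)(CC)OS(=O)(=O)C(F)(F)F
Why: Sulfonylation at −78 °C should be selective for the primary alcohol over the hindered tertiary one, and O-silylation of the tertiary alcohol in the same flask means the labile triflate never warms next to a free hydroxyl.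

**Alkenyl iodide fragment (C1′–C7′) and chain assembly**

Step 8
Reactants: 15 geraniol
Product: 16 geranyl 4-methoxybenzyl ether
Conditions: NaH, PMBCl, n-Bu4NI (cat.), THF/DMF, 0 → 23 °C
Reagents that add atoms: 4-methoxybenzyl chloride, COc1ccc(CCl)cc1
Why: Williamson etherification installs a protecting group that tolerates organolithium reagents and is later removed oxidatively.

Step 9
Reactants: 16 geranyl 4-methoxybenzyl ether
Product: 18 (4E)-6-[(4-methoxybenzyl)oxy]-4-methylhex-4-enal, via epoxide 17 (not isolated)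
Conditions: mCPBA (1.0 equiv), NaHCO3, CH2Cl2, −10 °C; then H5IO6, THF/H2O, 0 °C
Reagents that add atoms: 3-chloroperoxybenzoic acid (the aldehyde oxygen), OOC(=O)c1cccc(Cl)c1
Why: Prilezhaev epoxidation should select the more electron-rich distal alkene (the 2,3-alkene is deactivated by the allylic oxygen), and periodic acid cleaves the epoxide through its diol to the aldehyde with loss of acetone.

Step 10
Reactants: 18 (4E)-6-[(4-methoxybenzyl)oxy]-4-methylhex-4-enal
Product: 19 1-({[(2E)-7,7-dibromo-3-methylhepta-2,6-dien-1-yl]oxy}methyl)-4-methoxybenzene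
Conditions: CBr4 (2 equiv), PPh3 (4 equiv), CH2Cl2, 0 °C
Reagents that add atoms: carbon tetrabromide, BrC(Br)(Br)Br
Why: First stage of the Corey–Fuchs sequence, a Wittig reaction of the dibromomethylene ylide with the aldehyde.

Step 11
Reactants: 19 1-({[(2E)-7,7-dibromo-3-methylhepta-2,6-dien-1-yl]oxy}methyl)-4-methoxybenzene
Product: 21 1-methoxy-4-({[(2E)-3-methyloct-2-en-6-yn-1-yl]oxy}methyl)benzene, via lithium acetylide 20 (not isolated)
Conditions: n-BuLi (2.1 equiv), THF, −78 → 0 °C; MeI, −78 → 23 °C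
Reagents that add atoms: iodomethane, CI
Why: Second stage of the Corey–Fuchs sequence (bromine–lithium exchange, Fritsch–Buttenberg–Wiechell rearrangement, deprotonation) gives the lithium acetylide, which is C-methylated to the 2-alkyne.

Step 12
Reactants: 21 1-methoxy-4-({[(2E)-3-methyloct-2-en-6-yn-1-yl]oxy}methyl)benzene
Product: 23 1-({[(2E,6E)-7-iodo-3-methylocta-2,6-dien-1-yl]oxy}methyl)-4-methoxybenzene, via alkenylzirconocene chloride 22 (not isolated)
Conditions: Cp2Zr(H)Cl (2.2 equiv), THF, 45 °C; then I2, 0 °C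
Reagents that add atoms: iodine, II
Why: syn-Hydrozirconation of the 2-alkyne under equilibrating conditions (excess Cp2Zr(H)Cl) should place zirconium on the less hindered methyl-bearing carbon C7′, and iodinolysis with retention gives the (E)-2-iodoalkene, which fixes the C6′=C7′ geometry.

Step 13
Reactants: 23 1-({[(2E,6E)-7-iodo-3-methylocta-2,6-dien-1-yl]oxy}methyl)-4-methoxybenzene (1.3 equiv), 14 [(4R,5S)-2,2-dimethyl-5-{2-[(triethylsilyl)oxy]propan-2-yl}-1,3-dioxolan-4-yl]methyl trifluoromethanesulfonate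
Product: 26 SC 4-methoxybenzyl ether, via alkenyllithium 24 (not isolated), via alkenylmagnesium bromide 25 (not isolated)
Conditions: 23, t-BuLi (2.1 equiv per 23), Et2O, −78 °C; MgBr2·OEt2, −78 → 0 °C; then 14, CuBr·SMe2 (10 mol %), THF, −40 → 0 °C
Reagents that add atoms: none
Why: Iodine–lithium exchange and transmetalation proceed with retention, and copper-catalysed SN2 displacement of the primary triflate by the alkenyl Grignard reagent (Kotsuki-type Grignard–triflate coupling) should form C7′–C8′ without touching alkene geometry or stereocentres.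

Step 14
Reactants: 26 SC 4-methoxybenzyl ether
Product: 27 SC-OH, the side-chain alcohol
Conditions: DDQ (1.2 equiv), CH2Cl2/pH 7 buffer, 0 °C
Reagents that add atoms: none
Why: Oxidative PMB cleavage (hydride abstraction by DDQ, hydrolysis of the oxocarbenium ion) is orthogonal to the acetonide and the TES ether.

**Union, annulation and end game**

Step 15
Reactants: 9 5-hydroxy-3-(methoxymethoxy)-2-(trimethylsilyl)phenyl trifluoromethanesulfonate, 27 SC-OH
Product: 28 3-(methoxymethoxy)-5-(SC-oxy)-2-(trimethylsilyl)phenyl trifluoromethanesulfonate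
Conditions: PPh3, DIAD, THF, 0 → 23 °C
Reagents that add atoms: none
Why: Mitsunobu etherification (SN2 at the primary allylic carbon by the acidic phenol) runs under neutral conditions that should leave the silyl triflate intact.

Step 16
Reactants: 28 3-(methoxymethoxy)-5-(SC-oxy)-2-(trimethylsilyl)phenyl trifluoromethanesulfonate, 29 N,N-dimethylformamide, 30 dimethyl malonate
Product: 34 methyl 5-(methoxymethoxy)-7-(SC-oxy)-2-oxo-2H-chromene-3-carboxylate, via aryne 31 (not isolated), via ortho-quinone methide 32 (not isolated), via malonate adduct 33 (not isolated)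
Conditions: CsF (4 equiv), 30 (3 equiv), 29 as solvent, 23 → 50 °C
Reagents that add atoms: none
Why: Fluoride attacks silicon and triflate leaves to give aryne 31, whose triple bond is polarised by the inductively withdrawing OMOM group on the neighbouring carbon, so the formamide oxygen should add to the distal aryne carbon (future C8a) and the aryl anion beside OMOM closes onto the iminium carbon (C4 on C4a) by 4-exo-trig attack, the benzoxete then opening to ortho-quinone methide 32. Malonate anion adds to the exocyclic carbon of 32 (C4–C3) to give 33, whose phenoxide lactonises onto one ester by 6-exo-trig acyl substitution (O1–C2, closure of the pyranone ring), and E1cB loss of dimethylamine installs C3=C4. The reaction type is the known three-component coupling of arynes, DMF and active methylene esters to coumarin-3-carboxylates, here applied to an aryne carrying an unsaturated, protected side chain. No stereocentre is created (the C4 centre of 33 is lost on elimination), and the two tartrate-derived centres and both alkenes are spectators. The step needs regioselectivity in the first addition, secured by the 3-OMOM group (the 5-alkoxy group has only a weak, subordinate effect), and chemoselectivity for DMF over other aryne traps, secured by using DMF as solvent.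

Step 17
Reactants: 34 methyl 5-(methoxymethoxy)-7-(SC-oxy)-2-oxo-2H-chromene-3-carboxylate
Product: 35 5-(methoxymethoxy)-7-(SC-oxy)-2-oxo-2H-chromene-3-carboxylic acid
Conditions: LiOH·H2O (3 equiv), THF/H2O, 0 → 23 °C; aq. citric acid to pH 4
Reagents that add atoms: lithium hydroxide, [Li+].[OH-]
Why: Saponification of the activated ester; mild acidification recloses any opened lactone and should spare MOM, acetonide and the tertiary TES ether.

Step 18
Reactants: 35 5-(methoxymethoxy)-7-(SC-oxy)-2-oxo-2H-chromene-3-carboxylic acid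
Product: 36 5-(methoxymethoxy)-7-(SC-oxy)-2H-chromen-2-one
Conditions: Ag2CO3 (15 mol %), AcOH (10 mol %), DMSO, 110 °C
Reagents that add atoms: none
Why: Silver-catalysed protodecarboxylation of a coumarin-3-carboxylic acid (decarboxylative argentation at C3, then protonolysis) removes the carboxyl group that served to activate the methylene partner.

Step 19
Reactants: 36 5-(methoxymethoxy)-7-(SC-oxy)-2H-chromen-2-one
Product: 37 5-hydroxy-7-{[(2E,6E,9R,10S)-9,10,11-trihydroxy-3,7,11-trimethyldodeca-2,6-dien-1-yl]oxy}-2H-chromen-2-one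
Conditions: p-TsOH·H2O (0.3 equiv), MeOH, 35 °C
Reagents that add atoms: none
Why: Acid-catalysed transacetalisation and solvolysis in methanol should remove the MOM ether, the acetonide and the TES ether in one operation under conditions mild enough for the allylic aryl ether.

**Compound list**

1 | 2-bromoresorcinol (2-bromobenzene-1,3-diol) | Oc1cccc(O)c1Br | starting material
2 | 2-bromo-1,3-bis(trimethylsilyloxy)benzene | C[Si](C)(C)Oc1cccc(O[Si](C)(C)C)c1Br | intermediate
3 | [2,6-bis(trimethylsilyloxy)phenyl]lithium | [Li]c1c(O[Si](C)(C)C)cccc1O[Si](C)(C)C | intermediate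
4 | lithium 3-(trimethylsilyloxy)-2-(trimethylsilyl)phenoxide | [Li]Oc1cccc(O[Si](C)(C)C)c1[Si](C)(C)C | intermediate
5 | 3-(trimethylsilyloxy)-2-(trimethylsilyl)phenyl trifluoromethanesulfonate | C[Si](C)(C)Oc1cccc(OS(=O)(=O)C(F)(F)F)c1[Si](C)(C)C | intermediate
6 | 3-hydroxy-2-(trimethylsilyl)phenyl trifluoromethanesulfonate | C[Si](C)(C)c1c(O)cccc1OS(=O)(=O)C(F)(F)F | intermediate
7 | 3-(methoxymethoxy)-2-(trimethylsilyl)phenyl trifluoromethanesulfonate | C[Si](C)(C)c1c(OCOC)cccc1OS(=O)(=O)C(F)(F)F | intermediate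
8 | 3-(methoxymethoxy)-5-(4,4,5,5-tetramethyl-1,3,2-dioxaborolan-2-yl)-2-(trimethylsilyl)phenyl trifluoromethanesulfonate | C[Si](C)(C)c1c(OS(=O)(=O)C(F)(F)F)cc(B2OC(C)(C)C(C)(C)O2)cc1OCOC | intermediate
9 | 5-hydroxy-3-(methoxymethoxy)-2-(trimethylsilyl)phenyl trifluoromethanesulfonate | C[Si](C)(C)c1c(OS(=O)(=O)C(F)(F)F)cc(O)cc1OCOC | intermediate
10 | dimethyl (4S,5S)-2,2-dimethyl-1,3-dioxolane-4,5-dicarboxylate (dimethyl 2,3-O-isopropylidene-D-tartrate) | COC(=O)[C@H]1OC(C)(C)O[C@@H]1C(=O)OC | starting material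
11 | methyl (4S,5R)-5-(hydroxymethyl)-2,2-dimethyl-1,3-dioxolane-4-carboxylate | OC[C@H]1OC(C)(C)O[C@@H]1C(=O)OC | intermediate
12 | 2-[(4S,5R)-5-(hydroxymethyl)-2,2-dimethyl-1,3-dioxolan-4-yl]propan-2-ol | OC[C@H]1OC(C)(C)O[C@@H]1C(C)(C)O | intermediate
13 | [(4R,5S)-5-(2-hydroxypropan-2-yl)-2,2-dimethyl-1,3-dioxolan-4-yl]methyl trifluoromethanesulfonate | FC(F)(F)S(=O)(=O)OC[C@H]1OC(C)(C)O[C@@H]1C(C)(C)O | intermediate
14 | [(4R,5S)-2,2-dimethyl-5-{2-[(triethylsilyl)oxy]propan-2-yl}-1,3-dioxolan-4-yl]methyl trifluoromethanesulfonate | FC(F)(F)S(=O)(=O)OC[C@H]1OC(C)(C)O[C@@H]1C(C)(C)O[Si](CC)(CC)CC | intermediate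
15 | geraniol, (2E)-3,7-dimethylocta-2,6-dien-1-ol | CC(C)=CCC/C(C)=C/CO | starting material
16 | 1-({[(2E)-3,7-dimethylocta-2,6-dien-1-yl]oxy}methyl)-4-methoxybenzene (geranyl PMB ether) | COc1ccc(COC/C=C(\C)CCC=C(C)C)cc1 | intermediate
17 | 2-{(3E)-5-[(4-methoxybenzyl)oxy]-3-methylpent-3-en-1-yl}-3,3-dimethyloxirane (racemic at the oxirane carbon) | COc1ccc(COC/C=C(\C)CCC2OC2(C)C)cc1 | intermediate
18 | (4E)-6-[(4-methoxybenzyl)oxy]-4-methylhex-4-enal | COc1ccc(COC/C=C(\C)CCC=O)cc1 | intermediate
19 | 1-({[(2E)-7,7-dibromo-3-methylhepta-2,6-dien-1-yl]oxy}methyl)-4-methoxybenzene | COc1ccc(COC/C=C(\C)CCC=C(Br)Br)cc1 | intermediate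
20 | {(5E)-7-[(4-methoxybenzyl)oxy]-5-methylhept-5-en-1-yn-1-yl}lithium | COc1ccc(COC/C=C(\C)CCC#C[Li])cc1 | intermediate
21 | 1-methoxy-4-({[(2E)-3-methyloct-2-en-6-yn-1-yl]oxy}methyl)benzene | COc1ccc(COC/C=C(\C)CCC#CC)cc1 | intermediate
22 | chlorobis(cyclopentadienyl){(2E,6E)-8-[(4-methoxybenzyl)oxy]-6-methylocta-2,6-dien-2-yl}zirconium | COc1ccc(COC/C=C(\C)CC/C=C(\C)[Zr](Cl)(C2C=CC=C2)C2C=CC=C2)cc1 | intermediate
23 | 1-({[(2E,6E)-7-iodo-3-methylocta-2,6-dien-1-yl]oxy}methyl)-4-methoxybenzene | COc1ccc(COC/C=C(\C)CC/C=C(\C)I)cc1 | intermediate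
24 | {(2Z,6E)-8-[(4-methoxybenzyl)oxy]-6-methylocta-2,6-dien-2-yl}lithium (lithium in place of the iodine of 23, geometry retained) | COc1ccc(COC/C=C(\C)CC/C=C(\C)[Li])cc1 | intermediate
25 | bromo{(2E,6E)-8-[(4-methoxybenzyl)oxy]-6-methylocta-2,6-dien-2-yl}magnesium (geometry as in 23) | COc1ccc(COC/C=C(\C)CC/C=C(\C)[Mg]Br)cc1 | intermediate
26 | triethyl{[2-((4S,5R)-5-{(2E,6E)-8-[(4-methoxybenzyl)oxy]-2,6-dimethylocta-2,6-dien-1-yl}-2,2-dimethyl-1,3-dioxolan-4-yl)propan-2-yl]oxy}silane (SC 4-methoxybenzyl ether) | COc1ccc(COC/C=C(\C)CC/C=C(\C)C[C@H]2OC(C)(C)O[C@@H]2C(C)(C)O[Si](CC)(CC)CC)cc1 | intermediate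
27 | (2E,6E)-8-[(4R,5S)-2,2-dimethyl-5-{2-[(triethylsilyl)oxy]propan-2-yl}-1,3-dioxolan-4-yl]-3,7-dimethylocta-2,6-dien-1-ol (SC-OH) | OC/C=C(\C)CC/C=C(\C)C[C@H]1OC(C)(C)O[C@@H]1C(C)(C)O[Si](CC)(CC)CC | intermediate
28 | 5-{[(2E,6E)-8-((4R,5S)-2,2-dimethyl-5-{2-[(triethylsilyl)oxy]propan-2-yl}-1,3-dioxolan-4-yl)-3,7-dimethylocta-2,6-dien-1-yl]oxy}-3-(methoxymethoxy)-2-(trimethylsilyl)phenyl trifluoromethanesulfonate | C[Si](C)(C)c1c(OS(=O)(=O)C(F)(F)F)cc(OC/C=C(\C)CC/C=C(\C)C[C@H]2OC(C)(C)O[C@@H]2C(C)(C)O[Si](CC)(CC)CC)cc1OCOC | intermediate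
29 | N,N-dimethylformamide | CN(C)C=O | starting material
30 | dimethyl malonate | COC(=O)CC(=O)OC | starting material
31 | 3-(methoxymethoxy)-5-(SC-oxy)benzyne | COCOC1=CC(OC/C=C(\C)CC/C=C(\C)C[C@H]2OC(C)(C)O[C@@H]2C(C)(C)O[Si](CC)(CC)CC)=CC#C1 | intermediate
32 | 6-[(dimethylamino)methylidene]-5-(methoxymethoxy)-3-(SC-oxy)cyclohexa-2,4-dien-1-one (ortho-quinone methide) | CN(C)C=C1C(=O)C=C(OC/C=C(\C)CC/C=C(\C)C[C@H]2OC(C)(C)O[C@@H]2C(C)(C)O[Si](CC)(CC)CC)C=C1OCOC | intermediate
33 | dimethyl 2-{(dimethylamino)[2-hydroxy-6-(methoxymethoxy)-4-(SC-oxy)phenyl]methyl}malonate (both configurations at the benzylic carbon) | COC(=O)C(C(=O)OC)C(N(C)C)c1c(O)cc(OC/C=C(\C)CC/C=C(\C)C[C@H]2OC(C)(C)O[C@@H]2C(C)(C)O[Si](CC)(CC)CC)cc1OCOC | intermediate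
34 | methyl 7-{[(2E,6E)-8-((4R,5S)-2,2-dimethyl-5-{2-[(triethylsilyl)oxy]propan-2-yl}-1,3-dioxolan-4-yl)-3,7-dimethylocta-2,6-dien-1-yl]oxy}-5-(methoxymethoxy)-2-oxo-2H-chromene-3-carboxylate | COC(=O)c1cc2c(OCOC)cc(OC/C=C(\C)CC/C=C(\C)C[C@H]3OC(C)(C)O[C@@H]3C(C)(C)O[Si](CC)(CC)CC)cc2oc1=O | intermediate
35 | 7-{[(2E,6E)-8-((4R,5S)-2,2-dimethyl-5-{2-[(triethylsilyl)oxy]propan-2-yl}-1,3-dioxolan-4-yl)-3,7-dimethylocta-2,6-dien-1-yl]oxy}-5-(methoxymethoxy)-2-oxo-2H-chromene-3-carboxylic acid | OC(=O)c1cc2c(OCOC)cc(OC/C=C(\C)CC/C=C(\C)C[C@H]3OC(C)(C)O[C@@H]3C(C)(C)O[Si](CC)(CC)CC)cc2oc1=O | intermediate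
36 | 7-{[(2E,6E)-8-((4R,5S)-2,2-dimethyl-5-{2-[(triethylsilyl)oxy]propan-2-yl}-1,3-dioxolan-4-yl)-3,7-dimethylocta-2,6-dien-1-yl]oxy}-5-(methoxymethoxy)-2H-chromen-2-one | COCOc1cc(OC/C=C(\C)CC/C=C(\C)C[C@H]3OC(C)(C)O[C@@H]3C(C)(C)O[Si](CC)(CC)CC)cc2oc(=O)ccc12 | intermediate
37 | 5-hydroxy-7-{[(2E,6E,9R,10S)-9,10,11-trihydroxy-3,7,11-trimethyldodeca-2,6-dien-1-yl]oxy}-2H-chromen-2-one | C/C(=C\COc1cc(O)c2ccc(=O)oc2c1)CC/C=C(\C)C[C@@H](O)[C@H](O)C(C)(C)O | target

**Step count and risks**

Total step count: 19. Longest linear sequence: 12 steps (geraniol 15 to 37, steps 8 to 19).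

Steps most likely to fail:

1. Step 16 (aryne three-component annulation). The aryne may be consumed by pathways that compete with insertion into DMF (direct addition of fluoride or malonate anion, ene reaction with a chain alkene). The first addition may lose regiocontrol, malonate may add a second time to C4 of the product, and fluoride may partly remove the TES group. Fallback: set out from 27 and etherify commercial 5,7-dihydroxycoumarin (Oc1cc(O)c2ccc(=O)oc2c1) under Mitsunobu conditions (PPh3, DIAD, THF). The more acidic and less hindered 7-OH should react first, giving 5-hydroxy-7-(SC-oxy)-2H-chromen-2-one F1 after chromatographic removal of any 5-O and bis ether. F1 comes back to the route at 37 under the conditions of step 19, which remove its acetonide and TES ether.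

2. Step 18 (protodecarboxylation). Heating with a silver salt and acid at 110 °C may cause ionisation or Claisen rearrangement of the allylic aryl ether, or acid-promoted loss of the MOM, acetonide or TES groups, before decarboxylation is complete. Fallback: set out from 28 and treat it with CsF in 29, followed by aqueous work-up; hydrolysis of the DMF insertion product should give 2-hydroxy-6-(methoxymethoxy)-4-(SC-oxy)benzaldehyde F2. F2 is then heated with (triphenylphosphoranylidene)ketene, Ph3P=C=C=O, in toluene at 80–110 °C: the phenol adds to the ketene to give an acyl ylide, and intramolecular Wittig olefination of the aldehyde closes the pyranone without any carboxyl group. This comes back to the route at 36.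

3. Step 12 (hydrozirconation/iodination). Regiocontrol may be incomplete, with zirconium partly on C6′, so that an inseparable regioisomeric iodide is carried into the fragment coupling. Fallback: set out from 19 and treat it with n-BuLi (2 equiv) and then Me3SiCl to give {(5E)-7-[(4-methoxybenzyl)oxy]-5-methylhept-5-en-1-yn-1-yl}trimethylsilane F3. Hydroalumination of F3 with i-Bu2AlH in heptane is regiospecific (aluminium on the silicon-bearing carbon) and gives net trans addition; formation of the alanate with MeLi and alkylation with MeI then give {(2E,6E)-8-[(4-methoxybenzyl)oxy]-6-methylocta-2,6-dien-2-yl}trimethylsilane F4, with the new methyl cis to the chain. Ipso-iododesilylation of F4 with NIS (retention) comes back to the route at 23.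

**Further compounds**

F1 | step 16 | 5-hydroxy-7-{[(2E,6E)-8-((4R,5S)-2,2-dimethyl-5-{2-[(triethylsilyl)oxy]propan-2-yl}-1,3-dioxolan-4-yl)-3,7-dimethylocta-2,6-dien-1-yl]oxy}-2H-chromen-2-one | Oc1cc(OC/C=C(\C)CC/C=C(\C)C[C@H]3OC(C)(C)O[C@@H]3C(C)(C)O[Si](CC)(CC)CC)cc2oc(=O)ccc12
F2 | step 18 | 4-{[(2E,6E)-8-((4R,5S)-2,2-dimethyl-5-{2-[(triethylsilyl)oxy]propan-2-yl}-1,3-dioxolan-4-yl)-3,7-dimethylocta-2,6-dien-1-yl]oxy}-2-hydroxy-6-(methoxymethoxy)benzaldehyde | O=Cc1c(O)cc(OC/C=C(\C)CC/C=C(\C)C[C@H]2OC(C)(C)O[C@@H]2C(C)(C)O[Si](CC)(CC)CC)cc1OCOC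
F3 | step 12 | {(5E)-7-[(4-methoxybenzyl)oxy]-5-methylhept-5-en-1-yn-1-yl}trimethylsilane | COc1ccc(COC/C=C(\C)CCC#C[Si](C)(C)C)cc1
F4 | step 12 | {(2E,6E)-8-[(4-methoxybenzyl)oxy]-6-methylocta-2,6-dien-2-yl}trimethylsilane | COc1ccc(COC/C=C(\C)CC/C=C(\C)[Si](C)(C)C)cc1
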